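The route rests on cutting the O1–C2 bond of the inner dihydrofuran (O1, C2, C3, fused to ring B). C2 is benzylic to guaiacyl ring A and para to its free hydroxyl; taking two electrons and two protons from that phenol leaves C2 as the exocyclic, electron-poor carbon of a para-quinone methide, within reach of the ring B hydroxyl. One quinone-mediated anodic dehydrogenation forms O1–C2, closes the ring and sets C2 trans to the C3 centre installed by auxiliary-controlled alkylation. The precursor is an open 2,3-diarylpropanol with both phenols free and a formyl group para to the ring B hydroxyl, which shields ring B from oxidation and anchors the outer ring.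

Key step: step 11

Remarks: ring A is the guaiacyl ring, ring B the central ring, ring C the outer ring; O1/C2/C3 is the inner dihydrofuran and O1′/C2′/C3′ the outer one. The target is read as (2S,3R,2′S,3′R), both rings trans. Ring B carries its one-carbon handle as a formyl group through the closure and the C3 CH2OH is left free, so that no redox step is needed on the free-phenol product. The outer ring cannot be closed through a quinone methide once O1 is an ether, so it is made by aldol addition and acid closure. Alcohol 11 and both oxazolidinones are assumed to be purchased.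

Step 1
Reactants: 1 methyl vanillate (methyl 4-hydroxy-3-methoxybenzoate); 2 allyl bromide
Product: 3 methyl 4-(allyloxy)-3-methoxybenzoate
Conditions: K2CO3, acetone, reflux
Reagents that add atoms: none
Why: Williamson ether synthesis, the phenoxide displacing bromide from the allylic halide (SN2).

Step 2
Reactants: 3 methyl 4-(allyloxy)-3-methoxybenzoate
Product: 4 methyl 3-allyl-4-hydroxy-5-methoxybenzoate
Conditions: N,N-diethylaniline, 200 °C
Reagents that add atoms: none
Why: Aromatic Claisen rearrangement; the allyl group can only migrate to C5, the one free ortho position, and tautomerisation restores the phenol.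

Step 3
Reactants: 4 methyl 3-allyl-4-hydroxy-5-methoxybenzoate
Product: 5 methyl 3-allyl-4-(benzyloxy)-5-methoxybenzoate
Conditions: BnBr, K2CO3, DMF, 60 °C
Reagents that add atoms: benzyl bromide, BrCc1ccccc1
Why: Williamson benzylation of the phenol; the benzyl ether should survive ozone, enolate and hydride chemistry and is removed later together with the ring A benzyl ether.

Step 4
Reactants: 5 methyl 3-allyl-4-(benzyloxy)-5-methoxybenzoate
Product: 7 2-[2-(benzyloxy)-3-methoxy-5-(methoxycarbonyl)phenyl]acetic acid, via arylacetaldehyde 6 (not isolated)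
Conditions: O3, MeCN/H2O (9:1), 0 °C; then NaClO2, NaH2PO4, 0 °C to rt
Reagents that add atoms: ozone, [O-][O+]=O; sodium chlorite, [Na+].[O-]Cl=O
Why: Ozonolysis in aqueous acetonitrile gives the aldehyde and H2O2 directly and chlorite then performs a Pinnick oxidation with that H2O2 as hypochlorite scavenger; the terminal alkene reacts with ozone far faster than the benzyl ether or the ester-deactivated arene.

Step 5
Reactants: 7 2-[2-(benzyloxy)-3-methoxy-5-(methoxycarbonyl)phenyl]acetic acid; 8 (R)-4-benzyl-1,3-oxazolidin-2-one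
Product: 10 methyl 4-(benzyloxy)-3-{2-[(4R)-4-benzyl-2-oxo-1,3-oxazolidin-3-yl]-2-oxoethyl}-5-methoxybenzoate, via mixed pivalic anhydride 9 (not isolated)
Conditions: t-BuCOCl, Et3N, THF, −20 to 0 °C; then 8, LiCl, rt
Reagents that add atoms: none
Why: N-acylation of the oxazolidinone by the mixed anhydride under LiCl/Et3N activation, attack occurring at the less hindered arylacetyl carbonyl.

Step 6
Reactants: 11 [4-(benzyloxy)-3-methoxyphenyl]methanol
Product: 12 1-(benzyloxy)-4-(bromomethyl)-2-methoxybenzene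
Conditions: PBr3, Et2O, 0 °C
Reagents that add atoms: phosphorus tribromide, BrP(Br)Br
Why: Bromination of the benzylic alcohol through its phosphite ester (SN2); the electron-rich bromide is used at once.

Step 7
Reactants: 10 methyl 4-(benzyloxy)-3-{2-[(4R)-4-benzyl-2-oxo-1,3-oxazolidin-3-yl]-2-oxoethyl}-5-methoxybenzoate; 12 1-(benzyloxy)-4-(bromomethyl)-2-methoxybenzene
Product: 13 methyl 4-(benzyloxy)-3-{(2R)-1-[(4R)-4-benzyl-2-oxo-1,3-oxazolidin-3-yl]-3-[4-(benzyloxy)-3-methoxyphenyl]-1-oxopropan-2-yl}-5-methoxybenzoate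
Conditions: NaN(SiMe3)2, THF, −78 °C; then 12, −78 to −40 °C
Reagents that add atoms: none
Why: Evans asymmetric alkylation; the chelated Z-sodium enolate is benzylated on the face away from the C4 benzyl group of the (R)-auxiliary, which sets the future C3 centre as R.

Step 8
Reactants: 13 methyl 4-(benzyloxy)-3-{(2R)-1-[(4R)-4-benzyl-2-oxo-1,3-oxazolidin-3-yl]-3-[4-(benzyloxy)-3-methoxyphenyl]-1-oxopropan-2-yl}-5-methoxybenzoate
Product: 14 (2R)-2-[2-(benzyloxy)-5-(hydroxymethyl)-3-methoxyphenyl]-3-[4-(benzyloxy)-3-methoxyphenyl]propan-1-ol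
Conditions: LiAlH4, THF, 0 °C to rt; aq. potassium sodium tartrate
Reagents that add atoms: none
Why: Hydride reduction of the exocyclic imide carbonyl releases the auxiliary and the primary alcohol while the methyl ester goes to the benzylic alcohol in the same flask; afterwards the stereocentre is no longer α to a carbonyl and cannot epimerise.

Step 9
Reactants: 14 (2R)-2-[2-(benzyloxy)-5-(hydroxymethyl)-3-methoxyphenyl]-3-[4-(benzyloxy)-3-methoxyphenyl]propan-1-ol
Product: 15 4-(benzyloxy)-3-{(2R)-1-[4-(benzyloxy)-3-methoxyphenyl]-3-hydroxypropan-2-yl}-5-methoxybenzaldehyde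
Conditions: MnO2, CH2Cl2, rt
Reagents that add atoms: none
Why: Chemoselective benzylic oxidation; activated MnO2 oxidises the benzylic alcohol and leaves the aliphatic primary alcohol.

Step 10
Reactants: 15 4-(benzyloxy)-3-{(2R)-1-[4-(benzyloxy)-3-methoxyphenyl]-3-hydroxypropan-2-yl}-5-methoxybenzaldehyde
Product: 16 4-hydroxy-3-[(2R)-1-hydroxy-3-(4-hydroxy-3-methoxyphenyl)propan-2-yl]-5-methoxybenzaldehyde
Conditions: H2 (1 atm), 10% Pd/C, EtOAc, rt
Reagents that add atoms: none
Why: Hydrogenolysis of both aryl benzyl ethers; in EtOAc at 1 atm the vanillin-type aldehyde should be reduced much more slowly, and the reaction is stopped after two equivalents of H2.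

Step 11
Reactants: 16 4-hydroxy-3-[(2R)-1-hydroxy-3-(4-hydroxy-3-methoxyphenyl)propan-2-yl]-5-methoxybenzaldehyde
Product: 18 (2S,3R)-2-(4-hydroxy-3-methoxyphenyl)-3-(hydroxymethyl)-7-methoxy-2,3-dihydro-1-benzofuran-5-carbaldehyde, via para-quinone methide 17 (not isolated)
Conditions: divided cell, graphite-felt anode, platinum cathode, DDQ (20 mol %), LiClO4 (0.1 M), MeCN/AcOH (9:1), 16 at 0.01 M in the anolyte, anode held at the DDQH2/DDQ wave, 2.1 F/mol, rt
Reagents that add atoms: none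
Why: DDQ takes two electrons and two protons from the ring A 4-alkylguaiacol (the phenolic proton and, formally, hydride from the C2 methylene) to give the para-quinone methide 17, and the anode returns DDQH2 to DDQ while the cathode reduces protons to H2. The ring B hydroxyl then adds to the exocyclic carbon C2 of 17 in a 1,6-addition that is a 5-exo-trig closure, forming O1–C2 and restoring ring A as a phenol. The closest known reaction type is the quinone oxidation of 4-alkyl-2-methoxyphenols to para-quinone methides with capture by oxygen nucleophiles, made intramolecular here and run with anodic turnover of the quinone. C2 is controlled by the C3 centre: the ring closes through the envelope that keeps the ring A residue and the CH2OH group on opposite faces, so the trans ring, also the more stable one, should form. The step needs oxidation of ring A and not ring B, which the formyl group para to the ring B hydroxyl secures, and capture of the methide before it tautomerises to a stilbene, which the hydroxyl placed for five-ring closure secures. Holding the anode at the mediator wave and passing only 2 F/mol keeps free phenoxyl radicals (and their ortho coupling) out of the solution and limits re-oxidation of the product phenol.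

Step 12
Reactants: 18 (2S,3R)-2-(4-hydroxy-3-methoxyphenyl)-3-(hydroxymethyl)-7-methoxy-2,3-dihydro-1-benzofuran-5-carbaldehyde
Product: 19 [(2S,3R)-5-formyl-7-methoxy-2-[3-methoxy-4-(pivaloyloxy)phenyl]-2,3-dihydro-1-benzofuran-3-yl]methyl pivalate
Conditions: t-BuCOCl, pyridine, DMAP (cat.), CH2Cl2, 0 °C to rt
Reagents that add atoms: pivaloyl chloride, CC(C)(C)C(Cl)=O
Why: Acylation of the ring A phenol and the primary alcohol under nucleophilic catalysis; the pivalates should survive borohydride, acid and Heck conditions and fall in the final reduction.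

Step 13
Reactants: 20 4-bromo-2-methoxyphenol; 2 allyl bromide
Product: 21 1-(allyloxy)-4-bromo-2-methoxybenzene
Conditions: K2CO3, acetone, reflux
Reagents that add atoms: none
Why: Williamson ether synthesis (SN2 of the phenoxide on the allylic bromide).

Step 14
Reactants: 21 1-(allyloxy)-4-bromo-2-methoxybenzene
Product: 22 2-allyl-4-bromo-6-methoxyphenol
Conditions: N,N-diethylaniline, 200 °C
Reagents that add atoms: none
Why: Aromatic Claisen rearrangement to the only free ortho position; the para position is blocked by bromine.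

Step 15
Reactants: 22 2-allyl-4-bromo-6-methoxyphenol
Product: 23 1-allyl-5-bromo-3-methoxy-2-(methoxymethoxy)benzene
Conditions: MeOCH2Cl, i-Pr2NEt, CH2Cl2, 0 °C to rt
Reagents that add atoms: chloromethyl methyl ether, COCCl
Why: O-alkylation to the methoxymethyl ether, which should survive ozone, chlorite, enolisation and LiBH4 and is cleaved by the same acid that later closes the outer ring.

Step 16
Reactants: 23 1-allyl-5-bromo-3-methoxy-2-(methoxymethoxy)benzene
Product: 25 2-[5-bromo-3-methoxy-2-(methoxymethoxy)phenyl]acetic acid, via arylacetaldehyde 24 (not isolated)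
Conditions: O3, MeCN/H2O (9:1), 0 °C; then NaClO2, NaH2PO4, 0 °C to rt
Reagents that add atoms: ozone, [O-][O+]=O; sodium chlorite, [Na+].[O-]Cl=O
Why: Ozonolysis in aqueous acetonitrile followed by Pinnick oxidation in the same flask, as in step 4; the aryl bromide and the acetal are inert.

Step 17
Reactants: 25 2-[5-bromo-3-methoxy-2-(methoxymethoxy)phenyl]acetic acid; 26 (S)-4-benzyl-1,3-oxazolidin-2-one
Product: 28 (4S)-4-benzyl-3-{2-[5-bromo-3-methoxy-2-(methoxymethoxy)phenyl]acetyl}-1,3-oxazolidin-2-one, via mixed pivalic anhydride 27 (not isolated)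
Conditions: t-BuCOCl, Et3N, THF, −20 to 0 °C; then 26, LiCl, rt
Reagents that add atoms: none
Why: N-acylation of the oxazolidinone through the mixed anhydride, as in step 5.

Step 18
Reactants: 28 (4S)-4-benzyl-3-{2-[5-bromo-3-methoxy-2-(methoxymethoxy)phenyl]acetyl}-1,3-oxazolidin-2-one; 19 [(2S,3R)-5-formyl-7-methoxy-2-[3-methoxy-4-(pivaloyloxy)phenyl]-2,3-dihydro-1-benzofuran-3-yl]methyl pivalate
Product: 29 [(2S,3R)-5-{(1S,2S)-3-[(4S)-4-benzyl-2-oxo-1,3-oxazolidin-3-yl]-2-[5-bromo-3-methoxy-2-(methoxymethoxy)phenyl]-1-hydroxy-3-oxopropyl}-7-methoxy-2-[3-methoxy-4-(pivaloyloxy)phenyl]-2,3-dihydro-1-benzofuran-3-yl]methyl pivalate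
Conditions: 28, n-Bu2BOTf, i-Pr2NEt, CH2Cl2, −78 to 0 °C; then 19, −78 to 0 °C; pH 7 buffer, MeOH, H2O2, 0 °C
Reagents that add atoms: none
Why: Evans syn-aldol addition through the Z-boron enolate in a Zimmerman–Traxler chair; the (S)-auxiliary directs the aldehyde to the enolate face that makes the α-carbon S (the future C3′, R once the imide is reduced), and the carbinol centre formed with it is erased in step 20.

Step 19
Reactants: 29 the syn-aldol adduct of step 18
Product: 30 [(2S,3R)-5-{(1S,2R)-2-[5-bromo-3-methoxy-2-(methoxymethoxy)phenyl]-1,3-dihydroxypropyl}-7-methoxy-2-[3-methoxy-4-(pivaloyloxy)phenyl]-2,3-dihydro-1-benzofuran-3-yl]methyl pivalate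
Conditions: LiBH4, MeOH (1 equiv), THF, 0 °C
Reagents that add atoms: none
Why: Reductive cleavage of the N-acyloxazolidinone; borohydride should attack the activated exocyclic imide carbonyl much faster than the hindered pivalates, and the descriptor at the former α-carbon changes from S to R only because the priorities change.

Step 20
Reactants: 30 the 1,3-diol of step 19
Product: 32 [(2S,3R)-5-[(2S,3R)-5-bromo-3-(hydroxymethyl)-7-methoxy-2,3-dihydro-1-benzofuran-2-yl]-7-methoxy-2-[3-methoxy-4-(pivaloyloxy)phenyl]-2,3-dihydro-1-benzofuran-3-yl]methyl pivalate, via free phenol 31 (not isolated)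
Conditions: HCl (ca. 0.5 M), MeOH/THF (1:1), rt to 40 °C
Reagents that add atoms: none
Why: Acid removes the methoxymethyl acetal and ionises the secondary benzylic alcohol to a cation stabilised by the para oxygen O1 of ring B, which the freed ring C hydroxyl captures in a five-membered SN1 closure with the ring B residue trans to the C3′ CH2OH group, the kinetically and thermodynamically preferred isomer whatever the carbinol configuration, so only the C3′ centre from step 18 matters.

Step 21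
Reactants: 32 the bromide of step 20; 33 methyl acrylate
Product: 34 methyl (2E)-3-{(2S,3R)-3-(hydroxymethyl)-7-methoxy-2-[(2S,3R)-7-methoxy-2-[3-methoxy-4-(pivaloyloxy)phenyl]-3-[(pivaloyloxy)methyl]-2,3-dihydro-1-benzofuran-5-yl]-2,3-dihydro-1-benzofuran-5-yl}prop-2-enoate
Conditions: 33, Pd(OAc)2, P(o-tol)3, Et3N, DMF, 90 °C
Reagents that add atoms: none
Why: Mizoroki–Heck reaction of the unhindered aryl bromide; syn-insertion and syn-β-hydride elimination should give the E-cinnamate, and the free primary alcohol and the pivalates are spectators.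

Step 22
Reactants: 34 the cinnamate of step 21
Product: 35 (2E)-3-{(2S,3R)-2-[(2S,3R)-2-(4-hydroxy-3-methoxyphenyl)-3-(hydroxymethyl)-7-methoxy-2,3-dihydro-1-benzofuran-5-yl]-3-(hydroxymethyl)-7-methoxy-2,3-dihydro-1-benzofuran-5-yl}prop-2-en-1-ol (the target)
Conditions: i-Bu2AlH (excess), CH2Cl2, −78 to 0 °C; aq. potassium sodium tartrate
Reagents that add atoms: none
Why: DIBAL-H reduction takes the cinnamate 1,2 to the allylic alcohol and cleaves both pivalates in the same flask, releasing the ring A phenol and the C3 CH2OH; no stereocentre is α to a carbonyl, so none is at risk.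

Compound list
1 | methyl vanillate (methyl 4-hydroxy-3-methoxybenzoate) | COC(=O)c1ccc(O)c(OC)c1 | starting material
2 | allyl bromide | C=CCBr | starting material
3 | methyl 4-(allyloxy)-3-methoxybenzoate | COC(=O)c1ccc(OCC=C)c(OC)c1 | intermediate
4 | methyl 3-allyl-4-hydroxy-5-methoxybenzoate | COC(=O)c1cc(CC=C)c(O)c(OC)c1 | intermediate
5 | methyl 3-allyl-4-(benzyloxy)-5-methoxybenzoate | COC(=O)c1cc(CC=C)c(OCc2ccccc2)c(OC)c1 | intermediate
6 | methyl 4-(benzyloxy)-3-methoxy-5-(2-oxoethyl)benzoate (not isolated) | COC(=O)c1cc(CC=O)c(OCc2ccccc2)c(OC)c1 | intermediate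
7 | 2-[2-(benzyloxy)-3-methoxy-5-(methoxycarbonyl)phenyl]acetic acid | COC(=O)c1cc(CC(=O)O)c(OCc2ccccc2)c(OC)c1 | intermediate
8 | (R)-4-benzyl-1,3-oxazolidin-2-one | O=C1N[C@H](Cc2ccccc2)CO1 | starting material
9 | mixed anhydride of 7 with pivalic acid (not isolated) | COC(=O)c1cc(CC(=O)OC(=O)C(C)(C)C)c(OCc2ccccc2)c(OC)c1 | intermediate
10 | methyl 4-(benzyloxy)-3-{2-[(4R)-4-benzyl-2-oxo-1,3-oxazolidin-3-yl]-2-oxoethyl}-5-methoxybenzoate | COC(=O)c1cc(CC(=O)N2C(=O)OC[C@H]2Cc3ccccc3)c(OCc4ccccc4)c(OC)c1 | intermediate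
11 | [4-(benzyloxy)-3-methoxyphenyl]methanol | COc1cc(CO)ccc1OCc1ccccc1 | starting material
12 | 1-(benzyloxy)-4-(bromomethyl)-2-methoxybenzene | COc1cc(CBr)ccc1OCc1ccccc1 | intermediate
13 | methyl 4-(benzyloxy)-3-{(2R)-1-[(4R)-4-benzyl-2-oxo-1,3-oxazolidin-3-yl]-3-[4-(benzyloxy)-3-methoxyphenyl]-1-oxopropan-2-yl}-5-methoxybenzoate | COC(=O)c1cc([C@@H](Cc2ccc(OCc3ccccc3)c(OC)c2)C(=O)N4C(=O)OC[C@H]4Cc5ccccc5)c(OCc6ccccc6)c(OC)c1 | intermediate
14 | (2R)-2-[2-(benzyloxy)-5-(hydroxymethyl)-3-methoxyphenyl]-3-[4-(benzyloxy)-3-methoxyphenyl]propan-1-ol | OCc1cc([C@@H](Cc2ccc(OCc3ccccc3)c(OC)c2)CO)c(OCc4ccccc4)c(OC)c1 | intermediate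
15 | 4-(benzyloxy)-3-{(2R)-1-[4-(benzyloxy)-3-methoxyphenyl]-3-hydroxypropan-2-yl}-5-methoxybenzaldehyde | O=Cc1cc([C@@H](Cc2ccc(OCc3ccccc3)c(OC)c2)CO)c(OCc4ccccc4)c(OC)c1 | intermediate
16 | 4-hydroxy-3-[(2R)-1-hydroxy-3-(4-hydroxy-3-methoxyphenyl)propan-2-yl]-5-methoxybenzaldehyde (key-step precursor) | O=Cc1cc([C@@H](Cc2ccc(O)c(OC)c2)CO)c(O)c(OC)c1 | intermediate
17 | 4-hydroxy-3-[(2R)-1-hydroxy-3-(3-methoxy-4-oxocyclohexa-2,5-dien-1-ylidene)propan-2-yl]-5-methoxybenzaldehyde (para-quinone methide, not isolated) | O=Cc1cc([C@H](CO)C=C2C=CC(=O)C(OC)=C2)c(O)c(OC)c1 | intermediate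
18 | (2S,3R)-2-(4-hydroxy-3-methoxyphenyl)-3-(hydroxymethyl)-7-methoxy-2,3-dihydro-1-benzofuran-5-carbaldehyde (key-step product) | COc1cc([C@H]2Oc3c(OC)cc(C=O)cc3[C@@H]2CO)ccc1O | intermediate
19 | [(2S,3R)-5-formyl-7-methoxy-2-[3-methoxy-4-(pivaloyloxy)phenyl]-2,3-dihydro-1-benzofuran-3-yl]methyl pivalate | CC(C)(C)C(=O)Oc1ccc(cc1OC)[C@H]1Oc2c(OC)cc(C=O)cc2[C@@H]1COC(=O)C(C)(C)C | intermediate
20 | 4-bromo-2-methoxyphenol | COc1cc(Br)ccc1O | starting material
21 | 1-(allyloxy)-4-bromo-2-methoxybenzene | COc1cc(Br)ccc1OCC=C | intermediate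
22 | 2-allyl-4-bromo-6-methoxyphenol | COc1cc(Br)cc(CC=C)c1O | intermediate
23 | 1-allyl-5-bromo-3-methoxy-2-(methoxymethoxy)benzene | COCOc1c(CC=C)cc(Br)cc1OC | intermediate
24 | 2-[5-bromo-3-methoxy-2-(methoxymethoxy)phenyl]acetaldehyde (not isolated) | COCOc1c(CC=O)cc(Br)cc1OC | intermediate
25 | 2-[5-bromo-3-methoxy-2-(methoxymethoxy)phenyl]acetic acid | COCOc1c(CC(=O)O)cc(Br)cc1OC | intermediate
26 | (S)-4-benzyl-1,3-oxazolidin-2-one | O=C1N[C@@H](Cc2ccccc2)CO1 | starting material
27 | mixed anhydride of 25 with pivalic acid (not isolated) | COCOc1c(CC(=O)OC(=O)C(C)(C)C)cc(Br)cc1OC | intermediate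
28 | (4S)-4-benzyl-3-{2-[5-bromo-3-methoxy-2-(methoxymethoxy)phenyl]acetyl}-1,3-oxazolidin-2-one | COCOc1c(CC(=O)N2C(=O)OC[C@@H]2Cc3ccccc3)cc(Br)cc1OC | intermediate
29 | syn-aldol adduct: [(2S,3R)-5-{(1S,2S)-3-[(4S)-4-benzyl-2-oxo-1,3-oxazolidin-3-yl]-2-[5-bromo-3-methoxy-2-(methoxymethoxy)phenyl]-1-hydroxy-3-oxopropyl}-7-methoxy-2-[3-methoxy-4-(pivaloyloxy)phenyl]-2,3-dihydro-1-benzofuran-3-yl]methyl pivalate | CC(C)(C)C(=O)Oc1ccc(cc1OC)[C@H]1Oc2c(OC)cc(cc2[C@@H]1COC(=O)C(C)(C)C)[C@@H](O)[C@@H](C(=O)N1C(=O)OC[C@@H]1Cc1ccccc1)c1cc(Br)cc(OC)c1OCOC | intermediate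
30 | [(2S,3R)-5-{(1S,2R)-2-[5-bromo-3-methoxy-2-(methoxymethoxy)phenyl]-1,3-dihydroxypropyl}-7-methoxy-2-[3-methoxy-4-(pivaloyloxy)phenyl]-2,3-dihydro-1-benzofuran-3-yl]methyl pivalate | CC(C)(C)C(=O)Oc1ccc(cc1OC)[C@H]1Oc2c(OC)cc(cc2[C@@H]1COC(=O)C(C)(C)C)[C@@H](O)[C@@H](CO)c1cc(Br)cc(OC)c1OCOC | intermediate
31 | [(2S,3R)-5-[(1S,2R)-2-(5-bromo-2-hydroxy-3-methoxyphenyl)-1,3-dihydroxypropyl]-7-methoxy-2-[3-methoxy-4-(pivaloyloxy)phenyl]-2,3-dihydro-1-benzofuran-3-yl]methyl pivalate (not isolated) | CC(C)(C)C(=O)Oc1ccc(cc1OC)[C@H]1Oc2c(OC)cc(cc2[C@@H]1COC(=O)C(C)(C)C)[C@@H](O)[C@@H](CO)c1cc(Br)cc(OC)c1O | intermediate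
32 | [(2S,3R)-5-[(2S,3R)-5-bromo-3-(hydroxymethyl)-7-methoxy-2,3-dihydro-1-benzofuran-2-yl]-7-methoxy-2-[3-methoxy-4-(pivaloyloxy)phenyl]-2,3-dihydro-1-benzofuran-3-yl]methyl pivalate | CC(C)(C)C(=O)Oc1ccc(cc1OC)[C@H]1Oc2c(OC)cc(cc2[C@@H]1COC(=O)C(C)(C)C)[C@H]1Oc2c(OC)cc(Br)cc2[C@@H]1CO | intermediate
33 | methyl acrylate | C=CC(=O)OC | starting material
34 | methyl (2E)-3-{(2S,3R)-3-(hydroxymethyl)-7-methoxy-2-[(2S,3R)-7-methoxy-2-[3-methoxy-4-(pivaloyloxy)phenyl]-3-[(pivaloyloxy)methyl]-2,3-dihydro-1-benzofuran-5-yl]-2,3-dihydro-1-benzofuran-5-yl}prop-2-enoate | CC(C)(C)C(=O)Oc1ccc(cc1OC)[C@H]1Oc2c(OC)cc(cc2[C@@H]1COC(=O)C(C)(C)C)[C@H]1Oc2c(OC)cc(/C=C/C(=O)OC)cc2[C@@H]1CO | intermediate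
35 | (2E)-3-{(2S,3R)-2-[(2S,3R)-2-(4-hydroxy-3-methoxyphenyl)-3-(hydroxymethyl)-7-methoxy-2,3-dihydro-1-benzofuran-5-yl]-3-(hydroxymethyl)-7-methoxy-2,3-dihydro-1-benzofuran-5-yl}prop-2-en-1-ol | COc1cc([C@H]2Oc3c(OC)cc([C@H]4Oc5c(OC)cc(/C=C/CO)cc5[C@@H]4CO)cc3[C@@H]2CO)ccc1O | target

Total step count: 22. Longest linear sequence: 16 steps from methyl vanillate (steps 1–5, 7–12, 18–22).

Steps most likely to fail

1. Step 11. What may go wrong: re-oxidation of the product, which is itself a 4-alkylguaiacol, onward to the benzofuran; tautomerisation of the methide to a stilbene with loss of the C3 centre; coupling of phenoxyl radicals. Fallback, setting out from 7 and returning at 18: the O1–C2 bond is made by ionising a C2 carbinol and not by oxidising a C2–H bond. Acid 7 is taken through anhydride 9 and oxazolidinone 26 to the (S)-configured imide F1. An Evans syn-aldol addition (n-Bu2BOTf, i-Pr2NEt) to commercial 4-(benzyloxy)-3-methoxybenzaldehyde should give the adduct F2, and LiBH4 at 0 °C should cleave the auxiliary to the diol ester F3. Hydrogenolysis over Pd/C frees both phenols in the triol F4, and HCl in MeOH closes the trans ring through the para-hydroxybenzyl cation to the ester F5. LiAlH4 gives the triol F6, whose benzylic alcohol is oxidised with MnO2 to rejoin the route at 18.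

2. Step 20. What may go wrong: loss of the C3′ proton from the cation before the ring C phenol is free, which would scramble C3′; incomplete trans selectivity in the closure; acid-induced opening of the inner ring. Fallback, setting out from 19 and returning at 32: the outer ring is closed by forming C2′–C3′ in place of O1′–C2′, which also bypasses the aldol addition. NaBH4 reduces 19 to the benzylic alcohol F7. A Mitsunobu reaction (PPh3, DIAD) with the phenol ester F8, obtained from 25 with HCl in MeOH, gives the aryl benzyl ether F9, and diazo transfer (4-acetamidobenzenesulfonyl azide, DBU) gives the aryldiazoacetate F10. Rh2(S-PTTL)4 or its mirror image, chosen to give the (2′S) centre, should effect the intramolecular benzylic C–H insertion to the cis ester F11. DBU epimerises C3′ to the trans ester F12, and LiBH4 reduces its methyl ester to give 32.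

3. Step 7. What may go wrong: elimination of the arylacetyl enolate to a ketene, or epimerisation of the acidic α-aryl centre, either of which erodes the configuration of C3 with no later correction. Fallback, setting out from 7 and returning at 14: C3 is set by hydrogenation in place of enolate alkylation. A Perkin condensation of 7 with 4-(benzyloxy)-3-methoxybenzaldehyde (Ac2O, Et3N, 110 °C) gives the (E)-acrylic acid F13. Asymmetric hydrogenation with Ru(OAc)2[(R)-BINAP] or its antipode (H2, MeOH), the hand of the ligand being fixed by a trial run, should give the (R)-acid F14. LiAlH4 then reduces the acid and the ester to 14.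

Further compounds
F1 | step 11 | methyl 4-(benzyloxy)-3-{2-[(4S)-4-benzyl-2-oxo-1,3-oxazolidin-3-yl]-2-oxoethyl}-5-methoxybenzoate | COC(=O)c1cc(CC(=O)N2C(=O)OC[C@@H]2Cc3ccccc3)c(OCc4ccccc4)c(OC)c1
F2 | step 11 | methyl 4-(benzyloxy)-3-{(2S,3S)-1-[(4S)-4-benzyl-2-oxo-1,3-oxazolidin-3-yl]-3-[4-(benzyloxy)-3-methoxyphenyl]-3-hydroxy-1-oxopropan-2-yl}-5-methoxybenzoate | COc1cc(ccc1OCc1ccccc1)[C@@H](O)[C@@H](C(=O)N1C(=O)OC[C@@H]1Cc1ccccc1)c1cc(C(=O)OC)cc(OC)c1OCc1ccccc1
F3 | step 11 | methyl 4-(benzyloxy)-3-{(1S,2R)-1-[4-(benzyloxy)-3-methoxyphenyl]-1,3-dihydroxypropan-2-yl}-5-methoxybenzoate | COc1cc(ccc1OCc1ccccc1)[C@@H](O)[C@@H](CO)c1cc(C(=O)OC)cc(OC)c1OCc1ccccc1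
F4 | step 11 | methyl 3-[(1S,2R)-1,3-dihydroxy-1-(4-hydroxy-3-methoxyphenyl)propan-2-yl]-4-hydroxy-5-methoxybenzoate | COc1cc(ccc1O)[C@@H](O)[C@@H](CO)c1cc(C(=O)OC)cc(OC)c1O
F5 | step 11 | methyl (2S,3R)-2-(4-hydroxy-3-methoxyphenyl)-3-(hydroxymethyl)-7-methoxy-2,3-dihydro-1-benzofuran-5-carboxylate | COc1cc([C@H]2Oc3c(OC)cc(C(=O)OC)cc3[C@@H]2CO)ccc1O
F6 | step 11 | [(2S,3R)-2-(4-hydroxy-3-methoxyphenyl)-7-methoxy-2,3-dihydro-1-benzofuran-3,5-diyl]dimethanol | COc1cc([C@H]2Oc3c(OC)cc(CO)cc3[C@@H]2CO)ccc1O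
F7 | step 20 | [(2S,3R)-5-(hydroxymethyl)-7-methoxy-2-[3-methoxy-4-(pivaloyloxy)phenyl]-2,3-dihydro-1-benzofuran-3-yl]methyl pivalate | CC(C)(C)C(=O)Oc1ccc(cc1OC)[C@H]1Oc2c(OC)cc(CO)cc2[C@@H]1COC(=O)C(C)(C)C
F8 | step 20 | methyl 2-(5-bromo-2-hydroxy-3-methoxyphenyl)acetate | COC(=O)Cc1cc(Br)cc(OC)c1O
F9 | step 20 | [(2S,3R)-5-{[4-bromo-2-methoxy-6-(2-methoxy-2-oxoethyl)phenoxy]methyl}-7-methoxy-2-[3-methoxy-4-(pivaloyloxy)phenyl]-2,3-dihydro-1-benzofuran-3-yl]methyl pivalate | CC(C)(C)C(=O)Oc1ccc(cc1OC)[C@H]1Oc2c(OC)cc(COc3c(CC(=O)OC)cc(Br)cc3OC)cc2[C@@H]1COC(=O)C(C)(C)C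
F10 | step 20 | [(2S,3R)-5-{[4-bromo-2-(1-diazo-2-methoxy-2-oxoethyl)-6-methoxyphenoxy]methyl}-7-methoxy-2-[3-methoxy-4-(pivaloyloxy)phenyl]-2,3-dihydro-1-benzofuran-3-yl]methyl pivalate | CC(C)(C)C(=O)Oc1ccc(cc1OC)[C@H]1Oc2c(OC)cc(COc3c(C(=[N+]=[N-])C(=O)OC)cc(Br)cc3OC)cc2[C@@H]1COC(=O)C(C)(C)C
F11 | step 20 | methyl (2S,3R)-5-bromo-7-methoxy-2-{(2S,3R)-7-methoxy-2-[3-methoxy-4-(pivaloyloxy)phenyl]-3-[(pivaloyloxy)methyl]-2,3-dihydro-1-benzofuran-5-yl}-2,3-dihydro-1-benzofuran-3-carboxylate (cis ring) | CC(C)(C)C(=O)Oc1ccc(cc1OC)[C@H]1Oc2c(OC)cc(cc2[C@@H]1COC(=O)C(C)(C)C)[C@H]1Oc2c(OC)cc(Br)cc2[C@H]1C(=O)OC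
F12 | step 20 | methyl (2S,3S)-5-bromo-7-methoxy-2-{(2S,3R)-7-methoxy-2-[3-methoxy-4-(pivaloyloxy)phenyl]-3-[(pivaloyloxy)methyl]-2,3-dihydro-1-benzofuran-5-yl}-2,3-dihydro-1-benzofuran-3-carboxylate (trans ring) | CC(C)(C)C(=O)Oc1ccc(cc1OC)[C@H]1Oc2c(OC)cc(cc2[C@@H]1COC(=O)C(C)(C)C)[C@H]1Oc2c(OC)cc(Br)cc2[C@@H]1C(=O)OC
F13 | step 7 | (2E)-2-[2-(benzyloxy)-3-methoxy-5-(methoxycarbonyl)phenyl]-3-[4-(benzyloxy)-3-methoxyphenyl]prop-2-enoic acid | COC(=O)c1cc(/C(=C\c2ccc(OCc3ccccc3)c(OC)c2)C(=O)O)c(OCc4ccccc4)c(OC)c1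
F14 | step 7 | (2R)-2-[2-(benzyloxy)-3-methoxy-5-(methoxycarbonyl)phenyl]-3-[4-(benzyloxy)-3-methoxyphenyl]propanoic acid | COC(=O)c1cc([C@@H](Cc2ccc(OCc3ccccc3)c(OC)c2)C(=O)O)c(OCc4ccccc4)c(OC)c1
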